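## Analysis of the target

The target 29 consists of two highly oxygenated benzene rings joined by one methylene carbon; it has no stereocentre. Ring A is numbered from its methoxy carbon: C1 (OMe), C2 (acetyl), C3 (OH), C4 (CH2 bridge), C5 (OH), C6 (H). Ring B is hexasubstituted: going round from the bridge carbon it carries OH, CH3, OH, acetyl and OMe. The sensitive groups are the four free phenols, the two aryl methyl ethers that sit ortho to acetyl groups (cleaved by strong Lewis acids), the aryl ketones (over-reduction), and the methylene bridge between two electron-rich rings, which acid can cut by ipso protonation. The difficulty is regiochemical: the rings are near-twins that differ only in the place of the methyl ether (para to the bridge in ring A, ortho in ring B) and in the C-methyl of ring B, and the bridge is flanked by four ortho oxygens. The strategy rests on ring A. Without the C2 acetyl it is mirror-symmetric about the C1–C4 axis, so C2 and C6 are equivalent. Its C4 with the attached bridge can be carried by C2 of a cyclobutenone, while C1 and its oxygen arise from a ketene carbonyl as the only free phenol of a benzannulation product.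

## Retrosynthetic reasoning

**29 to 27.** The last bond made is C2–C(acetyl) of ring A. Removing it gives tetraphenol 27, in which ring B has no ring hydrogen and ring A has two equivalent ones, so one electrophilic acetylation can lead only to 29. The forward reaction must stop after one acyl group and spare the bridge; acylation through a nitrile does this, because the iminium salt 28 is strongly deactivated.

**27 to 24.** Three C–O operations lead back through 26 and 25 to phenol 24. In 24 the ring A oxygens are all different: free OH at C1, silyl ether at C5, benzyl ether at C3. Methylating the one free phenol places the methyl ether para to the bridge without any selectivity problem. Benzyl ethers are chosen for the other oxygens because hydrogenolysis spares methyl ethers that lie ortho to a ketone.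

**24 to 14 and 19 (key disconnection).** Bonds C1–C6 and C4–C5 of ring A are cut, and C5–C6 leaves as siloxyalkyne 19. The rest is cyclobutenone 14: its carbonyl carbon is C1, its CH2 is C2, its benzyloxy carbon is C3 and its bridge-bearing carbon is C4. The cut is made here and not at the bridge because a Friedel–Crafts union of two such rings would have to choose among several ring positions and would join two doubly ortho-substituted carbons. Building ring A onto a finished ring B avoids both problems and yields the three ring A oxygens already differentiated. The forward reaction must control one thing, the orientation of the alkyne when it adds to vinylketene 20.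

**19 to 15.** The terminal siloxyalkyne 19 comes from its C-silylated form 18 by removal of the carbon-bound silyl group, and 18 comes from ethynyltrimethylsilane 15 by oxidation of acetylide 16 to ynolate 17 and O-silylation. The carbon-bound silyl group blocks the carbon end of the ynolate during silylation.

**14 to 9 and 11.** The benzyl enol ether of 14 is cut to the acidic enol 13. The bond between the bridge carbon and C2 of the four-membered ring is then cut to aldehyde 9 and cyclobutane-1,3-dione 11, which is the hydrolysis product of commercial 3-ethoxycyclobut-2-en-1-one 10. A reductive alkylation is preferred to alkylation with a benzylic halide because it cannot give O-alkylation and needs no unstable electron-rich benzylic halide.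

**9 to 5.** The benzyl ethers of 9 are removed to give 8. The formyl carbon and then the acetyl carbon are cut off in turn, through 6, to the symmetric resorcinol 5. Each forward substitution has one possible site: the two free positions of 5 are equivalent, and 6 has one ring hydrogen left.

**5 to 1.** The C-methyl bond is cut. Forward, the bis-acetal 2 of commercial 5-methoxyresorcinol 1 is lithiated between its two acetal oxygens to give 3, methylated to 4 and deprotected.

## Alternatives that were turned down

Alternative 1: Ring B is unfolded into a 2-pyranone and a three-carbon ester.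
- Key step: the lithium enolate of methyl propanoate A3 would attack the lactone carbonyl of 4-methoxy-3-{[4-methoxy-2,6-bis(methoxymethoxy)phenyl]methyl}-6-methyl-2H-pyran-2-one A2. The ring opens, the carbon next to the freed methyl ketone closes onto the ester in a Claisen condensation, and aromatisation gives 1-[2,4-dihydroxy-6-methoxy-3-methyl-5-{[4-methoxy-2,6-bis(methoxymethoxy)phenyl]methyl}phenyl]ethan-1-one A1.
- For it: ring B appears in one operation with acetyl, C-methyl and methyl ether in place. A3 is a bulk chemical, and the sequence is probably a few steps shorter.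
- Against it: A2 offers the enolate four sites (lactone carbonyl, C6, C4 with loss of methoxide, and the acidic 6-methyl hydrogens). The carbon closure onto a hindered, α-branched ester competes with O-closure back to a pyranone. From A1 the end game is the same late acetylation of ring A as in the chosen route.
- Comparison: it is stronger on step count and on building ring B with its ketone in place. The chosen route offers a neutral, thermal pericyclic cascade with a single regiochemical question, and a ring B made by substitutions that each have one possible site.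

Alternative 2: Ring A is unfolded into commercial 4-methoxy-6-methyl-2H-pyran-2-one A6 and the enolate of 7-(benzyloxy)-5-methoxy-8-methyl-3,4-dihydro-2H-chromen-2-one A5.
- Key step: the enolate carbon of A5 would add to the carbonyl of A6. After ring opening, the carbon next to the freed methyl ketone would attack the aryl lactone carbonyl, closing ring A and releasing the ring B phenol in 1-[3-{[4-(benzyloxy)-2-hydroxy-6-methoxy-3-methylphenyl]methyl}-2,4-dihydroxy-6-methoxyphenyl]ethan-1-one A4.
- For it: it is the most convergent of the four plans, ring A arrives complete with acetyl and methyl ether, and the aryl ester is an activated acceptor for the closing step.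
- Against it: enolates of aryl esters fragment readily to a ketene and a phenoxide, and A5 has this pathway built in. A6 is again an ambident acceptor with acidic methyl hydrogens. A4 still lacks the ring B acetyl, so the last acylation must prefer the single CH of ring B over the single CH left on ring A, which rests on relative activation and not on structure.
- Comparison: it is shorter, but its final acylation is less secure than that of the chosen route, where ring B has no position left and the two positions of ring A are equivalent.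

Alternative 3: The same benzannulation is turned round to build ring B.
- Key step: 3-methoxy-2-{[4-methoxy-2,6-bis(methoxymethoxy)phenyl]methyl}cyclobut-2-en-1-one A8 would be heated with tri(propan-2-yl)(prop-1-yn-1-yloxy)silane A9 to give 4-{[4-methoxy-2,6-bis(methoxymethoxy)phenyl]methyl}-5-methoxy-2-methyl-3-{[tri(propan-2-yl)silyl]oxy}phenol A7.
- For it: A9 is an internal, alkyl-substituted siloxyalkyne of the best-tested kind and is more robust than terminal 19, so on the alkyne partner this plan is stronger. The ring B methyl ether of A7 comes directly from the vinylogous methyl ester of A8, ring A derives in a few steps from 1, and the route is shorter overall.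
- Against it: neither ring of A7 carries its acetyl, so two C-acylations remain on a diarylmethane whose rings are both unacylated, the state in which acid cuts the bridge most easily. The phenol and silyl ether that the annulation differentiates on ring B both end as OH, so the differentiation is unused. A8 needs the same dione alkylation as the cyclobutenone of the chosen route.
- Comparison: the chosen route offers a ring B that enters complete and deactivated, one acylation at the very end, and a lone phenol that is exactly the oxygen to be methylated.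

Key step: step 12

Remark on the chemistry: 13 is written as the enol tautomer of the 2-substituted cyclobutane-1,3-dione. The transient intermediates 7 and 21 are racemic, and the target has no stereocentre.

## Route

Step 1
Reactants: 1 5-methoxybenzene-1,3-diol (5-methoxyresorcinol)
Product: 2 1-methoxy-3,5-bis(methoxymethoxy)benzene
Conditions: NaH, MOMCl, DMF, 0 °C to rt
Reagents that add atoms: chloromethyl methyl ether, COCCl
Why: Williamson-type O-alkylation of both phenoxides; the hard electrophile in DMF favours O- over C-alkylation, and the acetals later serve as ortho-directing groups.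

Step 2
Reactants: 2 1-methoxy-3,5-bis(methoxymethoxy)benzene
Product: 4 5-methoxy-1,3-bis(methoxymethoxy)-2-methylbenzene, via aryllithium 3 (not isolated)
Conditions: n-BuLi, THF, 0 °C; then MeI, 0 °C to rt
Reagents that add atoms: iodomethane, CI
Why: Directed ortho-metalation; the hydrogen between the two chelating acetal groups is the most activated, ahead of the positions flanked by one acetal and the methoxy group, and aryllithium 3 is methylated by SN2.

Step 3
Reactants: 4 5-methoxy-1,3-bis(methoxymethoxy)-2-methylbenzene
Product: 5 5-methoxy-2-methylbenzene-1,3-diol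
Conditions: HCl (aq), MeOH, 50 °C
Reagents that add atoms: none
Why: Acid-catalysed transfer of the acetal groups to the solvent; the large excess of methanol should capture the methoxymethyl cation before the electron-rich ring does.

Step 4
Reactants: 5 5-methoxy-2-methylbenzene-1,3-diol
Product: 6 1-(2,4-dihydroxy-6-methoxy-3-methylphenyl)ethan-1-one
Conditions: AcOH, BF3·OEt2, 90 °C; then H2O
Reagents that add atoms: acetic acid, CC(=O)O
Why: Friedel–Crafts C-acylation of a phloroglucinol-type ring; the two free positions of 5 are equivalent, and the boron-chelated ortho-hydroxy ketone is deactivated against a second acylation.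

Step 5
Reactants: 6 1-(2,4-dihydroxy-6-methoxy-3-methylphenyl)ethan-1-one
Product: 8 3-acetyl-4,6-dihydroxy-2-methoxy-5-methylbenzaldehyde, via chloro(methoxy)methyl arene 7 (not isolated)
Conditions: Cl2CHOMe, TiCl4, CH2Cl2, −10 to 0 °C; then HCl (aq)
Reagents that add atoms: dichloromethyl methyl ether, COC(Cl)Cl; water, O
Why: Rieche formylation at the only ring hydrogen left, ortho to a phenol, followed by hydrolysis of 7; this avoids the chromone formation that an amide–POCl3 formylation would cause with an ortho-hydroxyacetophenone.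

Step 6
Reactants: 8 3-acetyl-4,6-dihydroxy-2-methoxy-5-methylbenzaldehyde
Product: 9 3-acetyl-4,6-bis(benzyloxy)-2-methoxy-5-methylbenzaldehyde
Conditions: BnBr, K2CO3, DMF, 50 °C
Reagents that add atoms: benzyl bromide, BrCc1ccccc1
Why: Williamson etherification; both phenols are hydrogen-bonded and hindered, hence DMF and gentle heating, while the doubly ortho-substituted ketone and aldehyde are too shielded for aldol condensation under carbonate.

Step 7
Reactants: 10 3-ethoxycyclobut-2-en-1-one
Product: 11 cyclobutane-1,3-dione
Conditions: HCl (1 M aq), rt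
Reagents that add atoms: water, O
Why: Acid hydrolysis of a vinylogous ester by addition–elimination at C3; the dione is made fresh because it degrades on storage.

Step 8
Reactants: 9 3-acetyl-4,6-bis(benzyloxy)-2-methoxy-5-methylbenzaldehyde; 11 cyclobutane-1,3-dione
Product: 13 2-{[3-acetyl-4,6-bis(benzyloxy)-2-methoxy-5-methylphenyl]methyl}-3-hydroxycyclobut-2-en-1-one, via alkylidene dione 12 (not isolated)
Conditions: Hantzsch ester, L-proline (cat.), CH2Cl2, rt
Reagents that add atoms: none
Why: Three-component reductive alkylation, established for five- and six-membered cyclic 1,3-diones: amine-catalysed Knoevenagel condensation gives 12, which the dihydropyridine reduces by conjugate hydride transfer before a second dione can add; the ketone is not touched.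

Step 9
Reactants: 13 2-{[3-acetyl-4,6-bis(benzyloxy)-2-methoxy-5-methylphenyl]methyl}-3-hydroxycyclobut-2-en-1-one
Product: 14 2-{[3-acetyl-4,6-bis(benzyloxy)-2-methoxy-5-methylphenyl]methyl}-3-(benzyloxy)cyclobut-2-en-1-one
Conditions: BnOH, PPh3, DIAD, THF, 0 °C to rt
Reagents that add atoms: benzyl alcohol, OCc1ccccc1
Why: Mitsunobu O-alkylation of a vinylogous carboxylic acid; the two carbonyl oxygens of 13 are equivalent, so one enol ether should result, and the neutral conditions avoid C-benzylation.

Step 10
Reactants: 15 ethynyltrimethylsilane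
Product: 18 tri(propan-2-yl){[(trimethylsilyl)ethynyl]oxy}silane, via lithium acetylide 16 (not isolated), via lithium ynolate 17 (not isolated)
Conditions: n-BuLi, THF, −78 °C; LiOOt-Bu (from t-BuOOH, LiN(SiMe3)2), −78 to 0 °C; TIPSOTf, −78 to 0 °C
Reagents that add atoms: tert-butyl hydroperoxide, CC(C)(C)OO; triisopropylsilyl trifluoromethanesulfonate, CC(C)[Si](OS(=O)(=O)C(F)(F)F)(C(C)C)C(C)C
Why: Oxidation of a lithium acetylide by lithium tert-butyl peroxide gives ynolate 17, and the bulky silyl triflate should react at oxygen as it does with alkyl ynolates; the carbon-bound trimethylsilyl group shields the carbon end against C-silylation.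

Step 11
Reactants: 18 tri(propan-2-yl){[(trimethylsilyl)ethynyl]oxy}silane
Product: 19 (ethynyloxy)tri(propan-2-yl)silane
Conditions: K2CO3 (cat.), MeOH/THF, 0 °C
Reagents that add atoms: none
Why: Base-catalysed methanolysis of an alkynyl–SiMe3 bond; methoxide attacks the unhindered trimethylsilyl group much faster than the shielded triisopropylsilyl ether, and siloxyalkynes add alcohols only under acid.

Step 12
Reactants: 14 2-{[3-acetyl-4,6-bis(benzyloxy)-2-methoxy-5-methylphenyl]methyl}-3-(benzyloxy)cyclobut-2-en-1-one; 19 (ethynyloxy)tri(propan-2-yl)silane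
Product: 24 4-{[3-acetyl-4,6-bis(benzyloxy)-2-methoxy-5-methylphenyl]methyl}-3-(benzyloxy)-5-{[tri(propan-2-yl)silyl]oxy}phenol, via vinylketene 20 (not isolated), via vinylcyclobutenone 21 (not isolated), via dienylketene 22 (not isolated), via cyclohexadienone 23 (not isolated)
Conditions: toluene, 110 °C, sealed tube, excess 19
Reagents that add atoms: none
Why: This is a Danheiser benzannulation of a cyclobutenone with a siloxyalkyne, the reaction type that gives resorcinol monosilyl ethers. On heating, 14 opens by a 4π electrocyclic reaction to vinylketene 20, whose electrophilic carbonyl carbon is attacked by the nucleophilic CH carbon of 19 in a regioselective [2+2] cycloaddition that gives 21 and forms bonds C1–C6 and C4–C5 of ring A. A second 4π opening gives dienylketene 22. Ring A then closes by a thermal, disrotatory 6π electrocyclization (bond C1–C2) to 23, which tautomerises to phenol 24. No stereocentre is formed. The step needs one regioselectivity, in the [2+2] event, and the oxygen lone pair of the siloxyalkyne secures it by polarising the triple bond so that the silyloxy carbon ends up next to the bridge-bearing carbon. Only the isomer of 22 with the ketene and the alkoxyvinyl group cis can cyclise, and reversible opening of 21 feeds it. The benzyloxy donor at C3 of 14 slows the first opening, hence 110 °C and an excess of 19.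

Step 13
Reactants: 24 4-{[3-acetyl-4,6-bis(benzyloxy)-2-methoxy-5-methylphenyl]methyl}-3-(benzyloxy)-5-{[tri(propan-2-yl)silyl]oxy}phenol
Product: 25 1-{4,6-bis(benzyloxy)-3-{[2-(benzyloxy)-4-methoxy-6-{[tri(propan-2-yl)silyl]oxy}phenyl]methyl}-2-methoxy-5-methylphenyl}ethan-1-one
Conditions: MeI, K2CO3, acetone, 40 °C
Reagents that add atoms: iodomethane, CI
Why: Williamson methylation of the only free phenol, which has two ortho hydrogens and is unhindered; dry carbonate in acetone should leave the shielded aryl silyl ether and the ketone alone.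

Step 14
Reactants: 25 1-{4,6-bis(benzyloxy)-3-{[2-(benzyloxy)-4-methoxy-6-{[tri(propan-2-yl)silyl]oxy}phenyl]methyl}-2-methoxy-5-methylphenyl}ethan-1-one
Product: 26 1-{4,6-bis(benzyloxy)-3-{[2-(benzyloxy)-6-hydroxy-4-methoxyphenyl]methyl}-2-methoxy-5-methylphenyl}ethan-1-one
Conditions: Bu4NF, AcOH, THF, 0 °C
Reagents that add atoms: none
Why: Fluoride-induced Si–O cleavage driven by the Si–F bond; acetic acid buffers the phenoxide so that the methyl ketone is not enolised.

Step 15
Reactants: 26 1-{4,6-bis(benzyloxy)-3-{[2-(benzyloxy)-6-hydroxy-4-methoxyphenyl]methyl}-2-methoxy-5-methylphenyl}ethan-1-one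
Product: 27 1-{3-[(2,6-dihydroxy-4-methoxyphenyl)methyl]-4,6-dihydroxy-2-methoxy-5-methylphenyl}ethan-1-one
Conditions: H2 (1 atm), Pd/C, EtOAc/MeOH, rt
Reagents that add atoms: none
Why: Catalytic hydrogenolysis of the three aryl benzyl ethers; the hindered, electron-rich aryl ketone and the aryl methyl ethers should survive at atmospheric pressure and room temperature.

Step 16
Reactants: 27 1-{3-[(2,6-dihydroxy-4-methoxyphenyl)methyl]-4,6-dihydroxy-2-methoxy-5-methylphenyl}ethan-1-one
Product: 29 1-{3-[(3-acetyl-2,6-dihydroxy-4-methoxyphenyl)methyl]-4,6-dihydroxy-2-methoxy-5-methylphenyl}ethan-1-one, via ketiminium chloride 28 (not isolated)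
Conditions: MeCN, ZnCl2, HCl (g), Et2O, 0 °C; then H2O, 80 °C
Reagents that add atoms: acetonitrile, CC#N; water, O
Why: Houben–Hoesch acylation; the nitrilium species attacks ring A at C2 (equivalent to C6), the only ring hydrogens in the molecule, and iminium salt 28 is deactivated against a second attack and is hydrolysed to the ketone by warm water.

## Compound list

1 | 5-methoxybenzene-1,3-diol | COc1cc(O)cc(O)c1 | starting material
2 | 1-methoxy-3,5-bis(methoxymethoxy)benzene | COCOc1cc(OC)cc(OCOC)c1 | intermediate
3 | [4-methoxy-2,6-bis(methoxymethoxy)phenyl]lithium | [Li]c1c(OCOC)cc(OC)cc1OCOC | intermediate (not isolated)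
4 | 5-methoxy-1,3-bis(methoxymethoxy)-2-methylbenzene | Cc1c(OCOC)cc(OC)cc1OCOC | intermediate
5 | 5-methoxy-2-methylbenzene-1,3-diol | Cc1c(O)cc(OC)cc1O | intermediate
6 | 1-(2,4-dihydroxy-6-methoxy-3-methylphenyl)ethan-1-one | CC(=O)c1c(O)c(C)c(O)cc1OC | intermediate
7 | 1-{3-[chloro(methoxy)methyl]-4,6-dihydroxy-2-methoxy-5-methylphenyl}ethan-1-one (racemic) | COC(Cl)c1c(O)c(C)c(O)c(C(C)=O)c1OC | intermediate (not isolated)
8 | 3-acetyl-4,6-dihydroxy-2-methoxy-5-methylbenzaldehyde | O=Cc1c(O)c(C)c(O)c(C(C)=O)c1OC | intermediate
9 | 3-acetyl-4,6-bis(benzyloxy)-2-methoxy-5-methylbenzaldehyde | O=Cc1c(OCc2ccccc2)c(C)c(OCc2ccccc2)c(C(C)=O)c1OC | intermediate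
10 | 3-ethoxycyclobut-2-en-1-one | CCOC1=CC(=O)C1 | starting material
11 | cyclobutane-1,3-dione | O=C1CC(=O)C1 | intermediate
12 | 2-{[3-acetyl-4,6-bis(benzyloxy)-2-methoxy-5-methylphenyl]methylidene}cyclobutane-1,3-dione | O=C1CC(=O)C1=Cc2c(OCc3ccccc3)c(C)c(OCc3ccccc3)c(C(C)=O)c2OC | intermediate (not isolated)
13 | 2-{[3-acetyl-4,6-bis(benzyloxy)-2-methoxy-5-methylphenyl]methyl}-3-hydroxycyclobut-2-en-1-one | O=C1CC(O)=C1Cc2c(OCc3ccccc3)c(C)c(OCc3ccccc3)c(C(C)=O)c2OC | intermediate
14 | 2-{[3-acetyl-4,6-bis(benzyloxy)-2-methoxy-5-methylphenyl]methyl}-3-(benzyloxy)cyclobut-2-en-1-one | O=C1CC(OCc2ccccc2)=C1Cc2c(OCc3ccccc3)c(C)c(OCc3ccccc3)c(C(C)=O)c2OC | intermediate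
15 | ethynyltrimethylsilane | C#C[Si](C)(C)C | starting material
16 | lithium (trimethylsilyl)acetylide | [Li]C#C[Si](C)(C)C | intermediate (not isolated)
17 | lithium 2-(trimethylsilyl)ethyn-1-olate | [Li]OC#C[Si](C)(C)C | intermediate (not isolated)
18 | tri(propan-2-yl){[(trimethylsilyl)ethynyl]oxy}silane | C[Si](C)(C)C#CO[Si](C(C)C)(C(C)C)C(C)C | intermediate
19 | (ethynyloxy)tri(propan-2-yl)silane | C#CO[Si](C(C)C)(C(C)C)C(C)C | intermediate
20 | 2-{[3-acetyl-4,6-bis(benzyloxy)-2-methoxy-5-methylphenyl]methyl}-3-(benzyloxy)buta-1,3-dien-1-one | O=C=C(Cc1c(OCc2ccccc2)c(C)c(OCc2ccccc2)c(C(C)=O)c1OC)C(OCc1ccccc1)=C | intermediate (not isolated)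
21 | 4-{[3-acetyl-4,6-bis(benzyloxy)-2-methoxy-5-methylphenyl]methyl}-4-[1-(benzyloxy)ethenyl]-3-{[tri(propan-2-yl)silyl]oxy}cyclobut-2-en-1-one (racemic) | O=C1C=C(O[Si](C(C)C)(C(C)C)C(C)C)C1(Cc2c(OCc3ccccc3)c(C)c(OCc3ccccc3)c(C(C)=O)c2OC)C(OCc2ccccc2)=C | intermediate (not isolated)
22 | (3E)-4-{[3-acetyl-4,6-bis(benzyloxy)-2-methoxy-5-methylphenyl]methyl}-5-(benzyloxy)-3-{[tri(propan-2-yl)silyl]oxy}hexa-1,3,5-trien-1-one (ketene and alkoxyvinyl groups cis) | O=C=C/C(O[Si](C(C)C)(C(C)C)C(C)C)=C(/Cc1c(OCc2ccccc2)c(C)c(OCc2ccccc2)c(C(C)=O)c1OC)C(OCc1ccccc1)=C | intermediate (not isolated)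
23 | 4-{[3-acetyl-4,6-bis(benzyloxy)-2-methoxy-5-methylphenyl]methyl}-5-(benzyloxy)-3-{[tri(propan-2-yl)silyl]oxy}cyclohexa-2,4-dien-1-one | O=C1C=C(O[Si](C(C)C)(C(C)C)C(C)C)C(Cc2c(OCc3ccccc3)c(C)c(OCc3ccccc3)c(C(C)=O)c2OC)=C(OCc2ccccc2)C1 | intermediate (not isolated)
24 | 4-{[3-acetyl-4,6-bis(benzyloxy)-2-methoxy-5-methylphenyl]methyl}-3-(benzyloxy)-5-{[tri(propan-2-yl)silyl]oxy}phenol | Oc1cc(O[Si](C(C)C)(C(C)C)C(C)C)c(Cc2c(OCc3ccccc3)c(C)c(OCc3ccccc3)c(C(C)=O)c2OC)c(OCc2ccccc2)c1 | intermediate
25 | 1-{4,6-bis(benzyloxy)-3-{[2-(benzyloxy)-4-methoxy-6-{[tri(propan-2-yl)silyl]oxy}phenyl]methyl}-2-methoxy-5-methylphenyl}ethan-1-one | COc1cc(O[Si](C(C)C)(C(C)C)C(C)C)c(Cc2c(OCc3ccccc3)c(C)c(OCc3ccccc3)c(C(C)=O)c2OC)c(OCc2ccccc2)c1 | intermediate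
26 | 1-{4,6-bis(benzyloxy)-3-{[2-(benzyloxy)-6-hydroxy-4-methoxyphenyl]methyl}-2-methoxy-5-methylphenyl}ethan-1-one | COc1cc(O)c(Cc2c(OCc3ccccc3)c(C)c(OCc3ccccc3)c(C(C)=O)c2OC)c(OCc2ccccc2)c1 | intermediate
27 | 1-{3-[(2,6-dihydroxy-4-methoxyphenyl)methyl]-4,6-dihydroxy-2-methoxy-5-methylphenyl}ethan-1-one | COc1cc(O)c(Cc2c(O)c(C)c(O)c(C(C)=O)c2OC)c(O)c1 | intermediate
28 | 1-(3-{[3-acetyl-4,6-dihydroxy-2-methoxy-5-methylphenyl]methyl}-2,4-dihydroxy-6-methoxyphenyl)ethan-1-iminium chloride | CC(=[NH2+])c1c(OC)cc(O)c(Cc2c(O)c(C)c(O)c(C(C)=O)c2OC)c1O.[Cl-] | intermediate (not isolated)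
29 | 1-{3-[(3-acetyl-2,6-dihydroxy-4-methoxyphenyl)methyl]-4,6-dihydroxy-2-methoxy-5-methylphenyl}ethan-1-one | COc1cc(O)c(Cc2c(O)c(C)c(O)c(C(C)=O)c2OC)c(O)c1C(C)=O | target

## Step count and least certain steps

Total: 16 steps. Longest linear sequence: 13 steps (steps 1–6, 8, 9, 12–16); step 7 and steps 10–11 are side branches.

**Step 12 (key step).** The donor-stabilised cyclobutenone may open too slowly, so that the terminal siloxyalkyne is lost first by a 1,3-silyl shift or by oligomerisation. The phenol formed may also be O-acylated by vinylketene that has not yet been trapped. The fallback sets out from 9 and from aryllithium 3 (made from 2 as in step 2) and joins the rings directly. Addition of 3 to the aldehyde of 9 at −78 °C, after transmetalation with CeCl3 to suppress enolisation of the shielded ketone, should give 1-{4,6-bis(benzyloxy)-3-{hydroxy[4-methoxy-2,6-bis(methoxymethoxy)phenyl]methyl}-2-methoxy-5-methylphenyl}ethan-1-one F1 (racemic). Et3SiH with CF3CO2H should remove the doubly benzylic hydroxyl by ionic hydrogenation and also the two acetal groups, whose methoxymethyl cation the silane reduces. The ketone, twisted out of conjugation by its two ortho substituents, should react far more slowly than the diarylmethyl cation. The product would be 1-{4,6-bis(benzyloxy)-3-[(2,6-dihydroxy-4-methoxyphenyl)methyl]-2-methoxy-5-methylphenyl}ethan-1-one F2. Partial loss of benzyl groups here would not matter, because hydrogenolysis as in step 15 follows and rejoins the route at 27.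

**Step 8.** The Knoevenagel condensation may stall at the doubly ortho-substituted aldehyde, the strained dione may be opened or tied up as an enaminone by the amine catalyst, or a second dione may add to 12 before hydride transfer. The fallback sets out from 9 and builds the four-membered ring by cycloaddition. NaBH4 at low temperature should reduce only the aldehyde to 1-[4,6-bis(benzyloxy)-3-(hydroxymethyl)-2-methoxy-5-methylphenyl]ethan-1-one F3. CBr4 and PPh3 should give 1-[4,6-bis(benzyloxy)-3-(bromomethyl)-2-methoxy-5-methylphenyl]ethan-1-one F4. Stille coupling with tributyl(ethoxyethynyl)stannane and Pd(PPh3)4, which tolerates the ketone, should give 1-[4,6-bis(benzyloxy)-3-(3-ethoxyprop-2-yn-1-yl)-2-methoxy-5-methylphenyl]ethan-1-one F5. The [2+2] cycloaddition of this 1-ethoxyalkyne with ketene gas in CH2Cl2 at 0 °C should give 2-{[3-acetyl-4,6-bis(benzyloxy)-2-methoxy-5-methylphenyl]methyl}-3-ethoxycyclobut-2-en-1-one F6. Dilute HCl, as in step 7, then hydrolyses the enol ether and rejoins the route at 13.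

**Step 11.** Methanolysis may also cleave the oxygen–silicon bond of the ynol ether, giving an ynolate and then an ester, or the sensitive terminal alkyne may be lost on isolation. The fallback sets out from 18 and 14 and moves the desilylation to after the ring synthesis. Heating 14 with 18 under the conditions of step 12 (same polarisation, the silyl-bearing carbon bonding to the ketene carbon) should give 4-{[3-acetyl-4,6-bis(benzyloxy)-2-methoxy-5-methylphenyl]methyl}-5-(benzyloxy)-3-{[tri(propan-2-yl)silyl]oxy}-2-(trimethylsilyl)phenol F7. Ipso protodesilylation of this electron-rich arylsilane with CF3CO2H in CH2Cl2 at 0 °C rejoins the route at 24.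

**Step 16.** Acid may cut the methylene bridge by ipso protonation of the still unacylated ring A, the nitrilium ion may attack a phenol oxygen instead of carbon, or conversion may be incomplete. The fallback sets out from 25 and replaces the electrophilic acylation by halogenation and cross-coupling on the protected compound. N-Bromosuccinimide at low temperature should brominate ring A, the only ring with hydrogen, mainly between the methoxy and benzyloxy groups and away from the bulky silyl ether, to give 1-{4,6-bis(benzyloxy)-3-{[2-(benzyloxy)-3-bromo-4-methoxy-6-{[tri(propan-2-yl)silyl]oxy}phenyl]methyl}-2-methoxy-5-methylphenyl}ethan-1-one F8; the other regioisomer would converge on the same target. Stille coupling with tributyl(1-ethoxyethenyl)stannane and Pd(P(t-Bu)3)2 in toluene should give 1-{4,6-bis(benzyloxy)-3-{[2-(benzyloxy)-3-(1-ethoxyethenyl)-4-methoxy-6-{[tri(propan-2-yl)silyl]oxy}phenyl]methyl}-2-methoxy-5-methylphenyl}ethan-1-one F9. Dilute aqueous HCl should hydrolyse the enol ether to 1-{3-{[3-acetyl-2-(benzyloxy)-4-methoxy-6-{[tri(propan-2-yl)silyl]oxy}phenyl]methyl}-4,6-bis(benzyloxy)-2-methoxy-5-methylphenyl}ethan-1-one F10. Bu4NF should then give 1-{3-{[3-acetyl-2-(benzyloxy)-6-hydroxy-4-methoxyphenyl]methyl}-4,6-bis(benzyloxy)-2-methoxy-5-methylphenyl}ethan-1-one F11, and hydrogenolysis as in step 15 reaches the route again at 29.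

## Further compounds

F1 | step 12 | 1-{4,6-bis(benzyloxy)-3-{hydroxy[4-methoxy-2,6-bis(methoxymethoxy)phenyl]methyl}-2-methoxy-5-methylphenyl}ethan-1-one (racemic) | COCOc1cc(OC)cc(OCOC)c1C(O)c1c(OCc2ccccc2)c(C)c(OCc2ccccc2)c(C(C)=O)c1OC
F2 | step 12 | 1-{4,6-bis(benzyloxy)-3-[(2,6-dihydroxy-4-methoxyphenyl)methyl]-2-methoxy-5-methylphenyl}ethan-1-one | COc1cc(O)c(Cc2c(OCc3ccccc3)c(C)c(OCc3ccccc3)c(C(C)=O)c2OC)c(O)c1
F3 | step 8 | 1-[4,6-bis(benzyloxy)-3-(hydroxymethyl)-2-methoxy-5-methylphenyl]ethan-1-one | CC(=O)c1c(OC)c(CO)c(OCc2ccccc2)c(C)c1OCc1ccccc1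
F4 | step 8 | 1-[4,6-bis(benzyloxy)-3-(bromomethyl)-2-methoxy-5-methylphenyl]ethan-1-one | CC(=O)c1c(OC)c(CBr)c(OCc2ccccc2)c(C)c1OCc1ccccc1
F5 | step 8 | 1-[4,6-bis(benzyloxy)-3-(3-ethoxyprop-2-yn-1-yl)-2-methoxy-5-methylphenyl]ethan-1-one | CCOC#CCc1c(OCc2ccccc2)c(C)c(OCc2ccccc2)c(C(C)=O)c1OC
F6 | step 8 | 2-{[3-acetyl-4,6-bis(benzyloxy)-2-methoxy-5-methylphenyl]methyl}-3-ethoxycyclobut-2-en-1-one | CCOC1=C(Cc2c(OCc3ccccc3)c(C)c(OCc3ccccc3)c(C(C)=O)c2OC)C(=O)C1
F7 | step 11 | 4-{[3-acetyl-4,6-bis(benzyloxy)-2-methoxy-5-methylphenyl]methyl}-5-(benzyloxy)-3-{[tri(propan-2-yl)silyl]oxy}-2-(trimethylsilyl)phenol | Oc1cc(OCc2ccccc2)c(Cc2c(OCc3ccccc3)c(C)c(OCc3ccccc3)c(C(C)=O)c2OC)c(O[Si](C(C)C)(C(C)C)C(C)C)c1[Si](C)(C)C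
F8 | step 16 | 1-{4,6-bis(benzyloxy)-3-{[2-(benzyloxy)-3-bromo-4-methoxy-6-{[tri(propan-2-yl)silyl]oxy}phenyl]methyl}-2-methoxy-5-methylphenyl}ethan-1-one | COc1cc(O[Si](C(C)C)(C(C)C)C(C)C)c(Cc2c(OCc3ccccc3)c(C)c(OCc3ccccc3)c(C(C)=O)c2OC)c(OCc2ccccc2)c1Br
F9 | step 16 | 1-{4,6-bis(benzyloxy)-3-{[2-(benzyloxy)-3-(1-ethoxyethenyl)-4-methoxy-6-{[tri(propan-2-yl)silyl]oxy}phenyl]methyl}-2-methoxy-5-methylphenyl}ethan-1-one | COc1cc(O[Si](C(C)C)(C(C)C)C(C)C)c(Cc2c(OCc3ccccc3)c(C)c(OCc3ccccc3)c(C(C)=O)c2OC)c(OCc2ccccc2)c1C(=C)OCC
F10 | step 16 | 1-{3-{[3-acetyl-2-(benzyloxy)-4-methoxy-6-{[tri(propan-2-yl)silyl]oxy}phenyl]methyl}-4,6-bis(benzyloxy)-2-methoxy-5-methylphenyl}ethan-1-one | COc1cc(O[Si](C(C)C)(C(C)C)C(C)C)c(Cc2c(OCc3ccccc3)c(C)c(OCc3ccccc3)c(C(C)=O)c2OC)c(OCc2ccccc2)c1C(C)=O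
F11 | step 16 | 1-{3-{[3-acetyl-2-(benzyloxy)-6-hydroxy-4-methoxyphenyl]methyl}-4,6-bis(benzyloxy)-2-methoxy-5-methylphenyl}ethan-1-one | COc1cc(O)c(Cc2c(OCc3ccccc3)c(C)c(OCc3ccccc3)c(C(C)=O)c2OC)c(OCc2ccccc2)c1C(C)=O
A1 | alternative 1 | 1-[2,4-dihydroxy-6-methoxy-3-methyl-5-{[4-methoxy-2,6-bis(methoxymethoxy)phenyl]methyl}phenyl]ethan-1-one | COc1cc(OCOC)c(Cc2c(O)c(C)c(O)c(C(C)=O)c2OC)c(OCOC)c1
A2 | alternative 1 | 4-methoxy-3-{[4-methoxy-2,6-bis(methoxymethoxy)phenyl]methyl}-6-methyl-2H-pyran-2-one | COCOc1cc(OC)cc(OCOC)c1Cc1c(OC)cc(C)oc1=O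
A3 | alternative 1 | methyl propanoate | CCC(=O)OC
A4 | alternative 2 | 1-[3-{[4-(benzyloxy)-2-hydroxy-6-methoxy-3-methylphenyl]methyl}-2,4-dihydroxy-6-methoxyphenyl]ethan-1-one | COc1cc(O)c(Cc2c(O)c(C)c(OCc3ccccc3)cc2OC)c(O)c1C(C)=O
A5 | alternative 2 | 7-(benzyloxy)-5-methoxy-8-methyl-3,4-dihydro-2H-chromen-2-one | O=C1CCc2c(OC)cc(OCc3ccccc3)c(C)c2O1
A6 | alternative 2 | 4-methoxy-6-methyl-2H-pyran-2-one | COc1cc(C)oc(=O)c1
A7 | alternative 3 | 4-{[4-methoxy-2,6-bis(methoxymethoxy)phenyl]methyl}-5-methoxy-2-methyl-3-{[tri(propan-2-yl)silyl]oxy}phenol | COc1cc(OCOC)c(Cc2c(O[Si](C(C)C)(C(C)C)C(C)C)c(C)c(O)cc2OC)c(OCOC)c1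
A8 | alternative 3 | 3-methoxy-2-{[4-methoxy-2,6-bis(methoxymethoxy)phenyl]methyl}cyclobut-2-en-1-one | COC1=C(Cc2c(OCOC)cc(OC)cc2OCOC)C(=O)C1
A9 | alternative 3 | tri(propan-2-yl)(prop-1-yn-1-yloxy)silane | CC#CO[Si](C(C)C)(C(C)C)C(C)C
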